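## Analysis of the target

The target 26 is a C30 bicyclic triterpenoid alcohol. Its core is a decalin (ring A: C1–C5 and C10; ring B: C5–C10) with a gem-dimethyl group on C4, an angular methyl on C10 and a tertiary carbinol at C8. C9 bears a sixteen-carbon chain (C11–C22, three methyl branches) holding two E-trisubstituted alkenes (C13=C14, C17=C18) and a terminal isopropylidene (C21=C22). The four stereocentres are contiguous: C5 (R), C10 (S), C9 (R) and C8 (R), which are locants 4a, 8a, 1 and 2 of the decahydronaphthalene name. H-5 and the C10 methyl lie on the same face, so the ring fusion is cis; C11 on C9 and the C8 methyl share that face, while the C8 hydroxyl lies on the opposite face, trans to C11. The tertiary alcohol eliminates under acid, and the three trisubstituted alkenes do not survive strong acids, peracids or hydrogenation, so the chain has to arrive after every oxidation, hydrogenation and Lewis-acid step. The hard points are the cis fusion (which the chair–chair cyclisation of an all-E polyene does not give), the quaternary C10 directly beside the quaternary C4, and C9, a tertiary centre wedged between the fully substituted C8 and C10. The strategy rests on the vicinal pair C5 (H) and C10 (CH3) in ring A: with a carbonyl at C1 they are the β- and α-carbons of a cyclohexenone, so a nucleophile can be added to C5 and a methyl group to C10 in one operation, the second bond forming anti to the first, which is the cis H/CH3 relationship.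

## Retrosynthetic reasoning

**C11–C12.** The chain is cut from the core at the one sp3–sp3 bond that leaves all three alkenes in a single piece. 26 comes from the sulfone 25 by reductive loss of the sulfonyl group, and 25 from the C11 sulfone 22 and the C15 allylic bromide 23. The polarity is chosen so that substitution occurs at the unhindered primary allylic carbon of 23 and not at C11, which is β-branched by C9 and its two fully substituted neighbours. The sulfonyl group also ends up homoallylic in 25, so its removal cannot move a double bond. The forward step has to alkylate a crowded α-sulfonyl carbanion in the presence of the C8 alkoxide.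

**C11–S and the oxidation level of C11.** 22 goes back through the sulfide 21 to the 8,11-diol 20 and the β-hydroxy ester 19, so C11 is the carbonyl carbon of an ester on C9. Only the primary hydroxyl of 20 is exchanged for sulfur; the tertiary one is carried free. All oxidation at sulfur is finished before 23 is introduced.

**C8–C9 (ring B).** 19 is an aldol. Cutting C8–C9 separates an ester α-carbon (C9) from a methyl-ketone carbon (C8), which sit on ring A as a two-carbon arm on C10 and a four-carbon chain on C5. An ester enolate cannot be generated beside a free methyl ketone, which is the stronger acid. The ketone therefore stays masked as its dioxolane in 14 while the ester is turned into the silyl ketene acetal 16, and the Lewis-acid-opened ketal serves as the electrophile. The price is the 2-hydroxyethyl ether 17, cleared in two steps through the iodide 18. The cyclisation has to set C8 and C9. An open transition state is wanted, because a metal-bridged aldol would hold O8 and C11 gauche, which on the chair this ring system prefers means cis.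

**C1=O.** The saturated ring A of 14 is traced back through the alkene 13 and the enol triflate 12 to the ketone 10. The C1 carbonyl serves only to make C5 and C10 reactive. It is removed by way of the enol triflate because a hydrazone or an alcohol at C1 would cyclise onto the ester three atoms away.

**C5–C6 and C10–CH3 (key disconnection).** 10 is cut at both bonds around the former enone: the C5 chain becomes the Grignard reagent 7, the C10 methyl becomes 8, and ring A becomes the enone 5. No other cut makes two adjacent stereocentres from one prochiral alkene, and this one leaves the C4 gem-dimethyl group as a spectator. The forward reaction must add to a β-carbon flanked by a quaternary carbon, choose one face of the enone under catalyst control, and then methylate the tetrasubstituted enolate on the face away from the new chain.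

**C10–C9 and the starting materials.** 5 is an α-substituted enone. Cutting the bond between C10 and the arm gives the α-iodoenone 2 and the zinc enolate 4 made from the bromoacetate 3. 2 comes from the enone 1 and 7 from the bromide 6. Compounds 1, 3, 6, 8 and 23 are purchased.

## Alternatives that were turned down

**Alternative 1:** Rings A and B would be cut together at C4–C5 and C9–C10, back to the achiral (Z)-dienyl β-keto ester A1. A chiral Brønsted acid assisted by a Lewis acid protonates the terminal alkene, and the cation is relayed through the Z alkene to the enol, giving the bicyclic keto ester A2.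
- **For:** it is clearly stronger in step economy, since one step from an acyclic precursor makes two rings, two bonds and C5/C10.
- **Against:** the cis fusion depends on the Z alkene reacting through a chair–boat or stepwise path, in which the C10 cation can relax towards the trans-fused product. The proton has to be delivered enantioselectively to an isopropylidene far from the binding β-keto ester, which itself chelates the Lewis acid. A2 arrives with a C8 ketone inside an enolisable β-keto ester, so methyl addition at C8 is blocked until the ester is reduced or masked.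
- **Comparison:** the chosen strategy is longer up to the bicycle, but its ring-fusion stereochemistry does not depend on the fidelity of a cationic relay, and C8 already carries its methyl group and its oxygen.

**Alternative 2:** Ring A would be formed at C1–C10 by a [3,3] shift. The potassium alkoxide of the bicyclo[2.2.2]octene vinyl carbinol A3 rearranges (anionic oxy-Cope) to the cis-fused octalone A4.
- **For:** the cis fusion is guaranteed by the cage geometry, which is at least as secure as the anti alkylation relied on here.
- **Against:** A3 needs three defined stereocentres in one absolute sense (an asymmetric cycloaddition, then vinyl addition to a ketone beside a quaternary carbon from the face of the alkene bridge). A4 has a C3 carbonyl to remove and a C8=C9 alkene without C11, so C11 on C9 and the oxygen on C8 would still have to be added to a trisubstituted alkene with control of two centres.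
- **Comparison:** in the chosen strategy C9, C11 and the C8 oxygen are present from the enone stage, and only one carbonyl has to be removed.

Key step: step 4

Assumption: the sense of induction of a ferrocenyl diphosphine–copper catalyst on a 2,4,4-trisubstituted cyclohexenone such as 5 cannot be assigned in advance; the ligand antipode meant throughout is the one that delivers the alkyl group to the Re face of C5.

## Route

Step 1
Reactants: 1 4,4-dimethylcyclohex-2-en-1-one
Product: 2 2-iodo-4,4-dimethylcyclohex-2-en-1-one
Conditions: I2, pyridine, CH2Cl2, 0 → 25 °C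
Reagents that add atoms: iodine, II
Why: α-Iodination of an enone by the iodine–pyridine protocol (conjugate addition of pyridine, iodination of the enolate, elimination of pyridine); C2 is the only vinylic α-position.

Step 2
Reactants: 2 2-iodo-4,4-dimethylcyclohex-2-en-1-one; 3 tert-butyl bromoacetate
Product: 5 tert-butyl 2-(3,3-dimethyl-6-oxocyclohex-1-en-1-yl)acetate, via the zinc enolate BrZnCH2CO2t-Bu 4 (not isolated)
Conditions: Zn dust (Me3SiCl-activated), THF, 25 °C; then 2, Pd2(dba)3 (2.5 mol %), XPhos (6 mol %), THF, 25–40 °C
Reagents that add atoms: none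
Why: Negishi coupling of a Reformatsky reagent with an alkenyl iodide: zerovalent palladium inserts into the C–I bond of 2, the zinc enolate transmetalates and reductive elimination forms the C10–C9 bond. The tert-butyl ester suppresses Claisen self-condensation here and shields the ester carbonyl from the Grignard reagent in step 4.

Step 3
Reactants: 6 2-(2-bromoethyl)-2-methyl-1,3-dioxolane
Product: 7 [2-(2-methyl-1,3-dioxolan-2-yl)ethyl]magnesium bromide
Conditions: Mg turnings (BrCH2CH2Br-activated), THF, 20–30 °C; titrated solution
Reagents that add atoms: magnesium, [Mg]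
Why: Oxidative insertion of magnesium into the primary C–Br bond (Grignard formation); the temperature is kept at or below 30 °C because this ketal Grignard reagent fragments on heating.

Step 4
Reactants: 5 tert-butyl 2-(3,3-dimethyl-6-oxocyclohex-1-en-1-yl)acetate; 7 [2-(2-methyl-1,3-dioxolan-2-yl)ethyl]magnesium bromide; 8 iodomethane
Product: 10 tert-butyl 2-[(1R,2R)-1,3,3-trimethyl-2-[2-(2-methyl-1,3-dioxolan-2-yl)ethyl]-6-oxocyclohexyl]acetate, via bromomagnesium enolate 9 (not isolated)
Conditions: CuBr·SMe2 (5 mol %), Josiphos-type ferrocenyl diphosphine (6 mol %; antipode chosen for Re-face delivery at C5), t-BuOMe, −78 °C, slow addition of 7 (1.5 equiv); then 8 (5 equiv), DMPU, −78 → −10 °C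
Reagents that add atoms: none
Why: This is a copper-catalysed asymmetric conjugate addition of a Grignard reagent to a cyclic enone with alkyl-halide trapping of the magnesium enolate, a three-component vicinal difunctionalisation. Transmetalation of 7 to the monovalent copper–diphosphine complex gives an alkylcopper species that binds the C5=C10 bond as a π-complex, adds at C5 to a trivalent copper intermediate and reductively eliminates, forming C5–C6 and leaving the bromomagnesium enolate 9 across C1–C10. C10 of 9 then displaces iodide from 8 in an SN2 step, forming C10–CH3; no ring is closed. C5 is set by the chiral ligand, which must deliver the alkyl group to the Re face (2R in 10). C10 is set by the substrate: in the half-chair enolate the new C5 chain, wedged between the C4 methyls and the C10 substituent, sits pseudo-axial, and 8 approaches C10 axially from the opposite face. The methyl therefore ends trans to the chain and cis to H-5 (1R in 10, the cis-fusion pattern), and the acetate arm is left cis to the chain, ready for ring B. The step needs 1,4- over 1,2-addition and over attack on the ester, which copper catalysis at −78 °C, slow addition and the bulky tert-butyl ester should secure. It also needs C- over O-methylation at C10 and not at C2, which a soft electrophile added in excess to the regiodefined enolate before any proton source should secure.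

Step 5
Reactants: 10 tert-butyl 2-[(1R,2R)-1,3,3-trimethyl-2-[2-(2-methyl-1,3-dioxolan-2-yl)ethyl]-6-oxocyclohexyl]acetate
Product: 12 tert-butyl 2-[(1R,6R)-1,5,5-trimethyl-6-[2-(2-methyl-1,3-dioxolan-2-yl)ethyl]-2-(trifluoromethanesulfonyloxy)cyclohex-2-en-1-yl]acetate, via potassium enolate 11 (not isolated)
Conditions: KN(SiMe3)2 (1.1 equiv), THF, −78 °C; PhNTf2 (1.2 equiv), −78 → 0 °C
Reagents that add atoms: N-phenylbis(trifluoromethanesulfonimide), O=S(=O)(N(c1ccccc1)S(=O)(=O)C(F)(F)F)C(F)(F)F
Why: Enol triflate formation: the ketone is more acidic than the ester and C10 is quaternary, so kinetic deprotonation can occur only at C2, and the potassium enolate 11 is O-sulfonylated by PhNTf2. The low temperature and the tert-butyl ester hold back attack of the enolate oxygen on the neighbouring ester.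

Step 6
Reactants: 12 tert-butyl 2-[(1R,6R)-1,5,5-trimethyl-6-[2-(2-methyl-1,3-dioxolan-2-yl)ethyl]-2-(trifluoromethanesulfonyloxy)cyclohex-2-en-1-yl]acetate
Product: 13 tert-butyl 2-[(1S,6R)-1,5,5-trimethyl-6-[2-(2-methyl-1,3-dioxolan-2-yl)ethyl]cyclohex-2-en-1-yl]acetate
Conditions: Pd(OAc)2 (5 mol %), PPh3 (10 mol %), n-Bu3N (3 equiv), HCO2H (2 equiv), DMF, 60 °C
Reagents that add atoms: none
Why: Palladium-catalysed formate reduction of an enol triflate: oxidative addition of the C–O bond to zerovalent palladium, formate exchange, loss of CO2 to the palladium hydride and reductive elimination. The amine-buffered medium leaves the ketal and the ester intact; the change of descriptor at the quaternary centre is only a change of priorities.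

Step 7
Reactants: 13 tert-butyl 2-[(1S,6R)-1,5,5-trimethyl-6-[2-(2-methyl-1,3-dioxolan-2-yl)ethyl]cyclohex-2-en-1-yl]acetate
Product: 14 tert-butyl 2-[(1R,2R)-1,3,3-trimethyl-2-[2-(2-methyl-1,3-dioxolan-2-yl)ethyl]cyclohexyl]acetate
Conditions: H2 (1 atm), Pd/C (10 %), EtOAc, 25 °C
Reagents that add atoms: none
Why: Heterogeneous hydrogenation of the disubstituted ring alkene completes the removal of the C1 oxygen; no stereocentre is formed (C1 and C2 become CH2) and no other reducible group is present.

Step 8
Reactants: 14 tert-butyl 2-[(1R,2R)-1,3,3-trimethyl-2-[2-(2-methyl-1,3-dioxolan-2-yl)ethyl]cyclohexyl]acetate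
Product: 16 tert-butyl({1-tert-butoxy-2-[(1S,2R)-1,3,3-trimethyl-2-[2-(2-methyl-1,3-dioxolan-2-yl)ethyl]cyclohexyl]ethenyl}oxy)dimethylsilane (E/Z mixture), via lithium ester enolate 15 (not isolated)
Conditions: LiN(i-Pr)2 (1.3 equiv), THF, −78 °C; t-BuMe2SiCl (1.5 equiv), DMPU, −78 → 0 °C; pentane, cold aq. NaHCO3
Reagents that add atoms: tert-butyldimethylsilyl chloride, CC(C)(C)[Si](C)(C)Cl
Why: With the ketone still masked as the ketal, C9 is the only acidic position, so deprotonation and O-silylation of the lithium enolate 15 give the silyl ketene acetal regiospecifically. Its double-bond geometry is immaterial because C11 becomes a carbonyl carbon again.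

Step 9
Reactants: 16 tert-butyl({1-tert-butoxy-2-[(1S,2R)-1,3,3-trimethyl-2-[2-(2-methyl-1,3-dioxolan-2-yl)ethyl]cyclohexyl]ethenyl}oxy)dimethylsilane
Product: 17 tert-butyl (1R,2R,4aR,8aS)-2-(2-hydroxyethoxy)-2,5,5,8a-tetramethyldecahydronaphthalene-1-carboxylate
Conditions: TiCl4 (1.1 equiv), CH2Cl2, −78 °C; aq. NaHCO3
Reagents that add atoms: none
Why: Intramolecular Mukaiyama aldol-type addition of the silyl ketene acetal to the oxocarbenium ion released from the dioxolane (6-enolexo-exo-trig) forms C8–C9 and ring B. No metal bridges the two oxygens, so the addition should run through an open antiperiplanar transition state on the ring B chair that has C1 axial and the C8 methyl equatorial; the other chair would push the ketene acetal carbon against C4. This places the C8 oxygen on the α face and C11 on the β face (trans-diaxial), i.e. 8R,9R in target numbering.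

Step 10
Reactants: 17 tert-butyl (1R,2R,4aR,8aS)-2-(2-hydroxyethoxy)-2,5,5,8a-tetramethyldecahydronaphthalene-1-carboxylate
Product: 18 tert-butyl (1R,2R,4aR,8aS)-2-(2-iodoethoxy)-2,5,5,8a-tetramethyldecahydronaphthalene-1-carboxylate
Conditions: I2, PPh3, imidazole, CH2Cl2, 0 → 25 °C
Reagents that add atoms: iodine, II
Why: Appel-type iodination of the primary alcohol through its alkoxyphosphonium ion; the tertiary ether and the tert-butyl ester are inert.

Step 11
Reactants: 18 tert-butyl (1R,2R,4aR,8aS)-2-(2-iodoethoxy)-2,5,5,8a-tetramethyldecahydronaphthalene-1-carboxylate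
Product: 19 tert-butyl (1R,2R,4aR,8aS)-2-hydroxy-2,5,5,8a-tetramethyldecahydronaphthalene-1-carboxylate
Conditions: Zn dust, EtOH, 75 °C; aq. NH4Cl
Reagents that add atoms: none
Why: Zinc inserts into the C–I bond and the β-alkoxy organozinc fragments (Boord-type reductive elimination), expelling ethene and freeing the C8 alkoxide. The C8–O bond is not touched, so the configuration at C8 is retained.

Step 12
Reactants: 19 tert-butyl (1R,2R,4aR,8aS)-2-hydroxy-2,5,5,8a-tetramethyldecahydronaphthalene-1-carboxylate
Product: 20 (1S,2R,4aR,8aS)-1-(hydroxymethyl)-2,5,5,8a-tetramethyldecahydronaphthalen-2-ol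
Conditions: LiAlH4 (3 equiv), THF, 0 → 65 °C; aq. NaOH work-up
Reagents that add atoms: none
Why: Hydride reduction of the hindered tert-butyl ester to the primary alcohol; the tertiary alkoxide formed first is inert. C9 keeps its configuration (the descriptor changes only through the priorities).

Step 13
Reactants: 20 (1S,2R,4aR,8aS)-1-(hydroxymethyl)-2,5,5,8a-tetramethyldecahydronaphthalen-2-ol
Product: 21 (1R,2R,4aR,8aS)-2,5,5,8a-tetramethyl-1-[(phenylsulfanyl)methyl]decahydronaphthalen-2-ol
Conditions: PhSSPh (1.5 equiv), n-Bu3P (1.5 equiv), pyridine, 25 → 50 °C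
Reagents that add atoms: diphenyl disulfide, c1ccc(SSc2ccccc2)cc1
Why: Mitsunobu-type thioetherification with a disulfide and a phosphine: only the primary hydroxyl forms an alkoxyphosphonium ion, which benzenethiolate displaces at C11 in an SN2 step. The tertiary hydroxyl does not react and C9 is not involved.

Step 14
Reactants: 21 (1R,2R,4aR,8aS)-2,5,5,8a-tetramethyl-1-[(phenylsulfanyl)methyl]decahydronaphthalen-2-ol
Product: 22 (1R,2R,4aR,8aS)-1-[(benzenesulfonyl)methyl]-2,5,5,8a-tetramethyldecahydronaphthalen-2-ol
Conditions: mCPBA (2.2 equiv), NaHCO3, CH2Cl2, 0 → 25 °C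
Reagents that add atoms: 3-chloroperoxybenzoic acid, OOC(=O)c1cccc(Cl)c1
Why: Peracid oxidation of the sulfide through the sulfoxide to the sulfone; no alkene is present yet and the tertiary alcohol is inert.

Step 15
Reactants: 22 (1R,2R,4aR,8aS)-1-[(benzenesulfonyl)methyl]-2,5,5,8a-tetramethyldecahydronaphthalen-2-ol; 23 (2E,6E)-1-bromo-3,7,11-trimethyldodeca-2,6,10-triene
Product: 25 (1R,2R,4aR,8aS)-1-[(3E,7E)-1-(benzenesulfonyl)-4,8,12-trimethyltrideca-3,7,11-trien-1-yl]-2,5,5,8a-tetramethyldecahydronaphthalen-2-ol (both C11 epimers), via dilithio sulfone 24 (not isolated)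
Conditions: n-BuLi (2.2 equiv), THF, −78 → −20 °C; DMPU; 23 (1.2 equiv), −78 → 0 °C
Reagents that add atoms: none
Why: Sulfone alkylation: double deprotonation gives the alkoxide/α-sulfonyl carbanion 24, whose carbon attacks the primary allylic bromide in an SN2 step, forming C11–C12 with the E alkenes of 23 untouched. The new centre at C11 is of no consequence because the sulfonyl group is removed next.

Step 16
Reactants: 25 (1R,2R,4aR,8aS)-1-[(3E,7E)-1-(benzenesulfonyl)-4,8,12-trimethyltrideca-3,7,11-trien-1-yl]-2,5,5,8a-tetramethyldecahydronaphthalen-2-ol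
Product: 26 (1R,2R,4aR,8aS)-2,5,5,8a-tetramethyl-1-[(3E,7E)-4,8,12-trimethyltrideca-3,7,11-trien-1-yl]decahydronaphthalen-2-ol (target)
Conditions: Na/Hg (6 % Na), Na2HPO4, MeOH/THF, −20 → 0 °C
Reagents that add atoms: none
Why: Reductive desulfonylation by electron transfer from sodium amalgam: the C11–S bond cleaves and the carbanion is protonated by methanol. The sulfonyl group is homoallylic, not allylic, so no double bond migrates, and the isolated alkenes and the tertiary alcohol are not reduced.

## Compound list

1 | 4,4-dimethylcyclohex-2-en-1-one | CC1(C)CCC(=O)C=C1 | starting material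
2 | 2-iodo-4,4-dimethylcyclohex-2-en-1-one | CC1(C)CCC(=O)C(I)=C1 | intermediate
3 | tert-butyl bromoacetate | CC(C)(C)OC(=O)CBr | starting material
4 | (2-tert-butoxy-2-oxoethyl)zinc bromide | CC(C)(C)OC(=O)C[Zn]Br | intermediate
5 | tert-butyl 2-(3,3-dimethyl-6-oxocyclohex-1-en-1-yl)acetate | CC(C)(C)OC(=O)CC1=CC(C)(C)CCC1=O | intermediate
6 | 2-(2-bromoethyl)-2-methyl-1,3-dioxolane | CC1(CCBr)OCCO1 | starting material
7 | [2-(2-methyl-1,3-dioxolan-2-yl)ethyl]magnesium bromide | CC1(CC[Mg]Br)OCCO1 | intermediate
8 | iodomethane | CI | starting material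
9 | bromomagnesium (3R)-2-(2-tert-butoxy-2-oxoethyl)-4,4-dimethyl-3-[2-(2-methyl-1,3-dioxolan-2-yl)ethyl]cyclohex-1-en-1-olate | CC(C)(C)OC(=O)CC1=C(O[Mg]Br)CCC(C)(C)[C@H]1CCC2(C)OCCO2 | intermediate
10 | tert-butyl 2-[(1R,2R)-1,3,3-trimethyl-2-[2-(2-methyl-1,3-dioxolan-2-yl)ethyl]-6-oxocyclohexyl]acetate | CC(C)(C)OC(=O)C[C@@]1(C)C(=O)CCC(C)(C)[C@H]1CCC2(C)OCCO2 | intermediate
11 | potassium (5R,6R)-6-(2-tert-butoxy-2-oxoethyl)-4,4,6-trimethyl-5-[2-(2-methyl-1,3-dioxolan-2-yl)ethyl]cyclohex-1-en-1-olate | CC(C)(C)OC(=O)C[C@@]1(C)C(O[K])=CCC(C)(C)[C@H]1CCC2(C)OCCO2 | intermediate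
12 | tert-butyl 2-[(1R,6R)-1,5,5-trimethyl-6-[2-(2-methyl-1,3-dioxolan-2-yl)ethyl]-2-(trifluoromethanesulfonyloxy)cyclohex-2-en-1-yl]acetate | CC(C)(C)OC(=O)C[C@@]1(C)C(OS(=O)(=O)C(F)(F)F)=CCC(C)(C)[C@H]1CCC2(C)OCCO2 | intermediate
13 | tert-butyl 2-[(1S,6R)-1,5,5-trimethyl-6-[2-(2-methyl-1,3-dioxolan-2-yl)ethyl]cyclohex-2-en-1-yl]acetate | CC(C)(C)OC(=O)C[C@@]1(C)C=CCC(C)(C)[C@H]1CCC2(C)OCCO2 | intermediate
14 | tert-butyl 2-[(1R,2R)-1,3,3-trimethyl-2-[2-(2-methyl-1,3-dioxolan-2-yl)ethyl]cyclohexyl]acetate | CC(C)(C)OC(=O)C[C@@]1(C)CCCC(C)(C)[C@H]1CCC2(C)OCCO2 | intermediate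
15 | lithium 1-tert-butoxy-2-[(1S,2R)-1,3,3-trimethyl-2-[2-(2-methyl-1,3-dioxolan-2-yl)ethyl]cyclohexyl]ethen-1-olate | CC(C)(C)OC(O[Li])=C[C@@]1(C)CCCC(C)(C)[C@H]1CCC2(C)OCCO2 | intermediate
16 | tert-butyl({1-tert-butoxy-2-[(1S,2R)-1,3,3-trimethyl-2-[2-(2-methyl-1,3-dioxolan-2-yl)ethyl]cyclohexyl]ethenyl}oxy)dimethylsilane (E/Z mixture) | CC(C)(C)OC(O[Si](C)(C)C(C)(C)C)=C[C@@]1(C)CCCC(C)(C)[C@H]1CCC2(C)OCCO2 | intermediate
17 | tert-butyl (1R,2R,4aR,8aS)-2-(2-hydroxyethoxy)-2,5,5,8a-tetramethyldecahydronaphthalene-1-carboxylate | CC(C)(C)OC(=O)[C@@H]1[C@@]2(C)CCCC(C)(C)[C@H]2CC[C@@]1(C)OCCO | intermediate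
18 | tert-butyl (1R,2R,4aR,8aS)-2-(2-iodoethoxy)-2,5,5,8a-tetramethyldecahydronaphthalene-1-carboxylate | CC(C)(C)OC(=O)[C@@H]1[C@@]2(C)CCCC(C)(C)[C@H]2CC[C@@]1(C)OCCI | intermediate
19 | tert-butyl (1R,2R,4aR,8aS)-2-hydroxy-2,5,5,8a-tetramethyldecahydronaphthalene-1-carboxylate | CC(C)(C)OC(=O)[C@@H]1[C@@]2(C)CCCC(C)(C)[C@H]2CC[C@@]1(C)O | intermediate
20 | (1S,2R,4aR,8aS)-1-(hydroxymethyl)-2,5,5,8a-tetramethyldecahydronaphthalen-2-ol | OC[C@@H]1[C@@]2(C)CCCC(C)(C)[C@H]2CC[C@@]1(C)O | intermediate
21 | (1R,2R,4aR,8aS)-2,5,5,8a-tetramethyl-1-[(phenylsulfanyl)methyl]decahydronaphthalen-2-ol | c1ccccc1SC[C@@H]2[C@@]3(C)CCCC(C)(C)[C@H]3CC[C@@]2(C)O | intermediate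
22 | (1R,2R,4aR,8aS)-1-[(benzenesulfonyl)methyl]-2,5,5,8a-tetramethyldecahydronaphthalen-2-ol | O=S(=O)(C[C@@H]1[C@@]2(C)CCCC(C)(C)[C@H]2CC[C@@]1(C)O)c1ccccc1 | intermediate
23 | (2E,6E)-1-bromo-3,7,11-trimethyldodeca-2,6,10-triene ((E,E)-farnesyl bromide) | CC(C)=CCC/C(C)=C/CC/C(C)=C/CBr | starting material
24 | dilithio derivative of 22 (lithium alkoxide at C8, lithium on the sulfonyl-bearing C11) | [Li]C([C@@H]1[C@@]2(C)CCCC(C)(C)[C@H]2CC[C@@]1(C)O[Li])S(=O)(=O)c1ccccc1 | intermediate
25 | (1R,2R,4aR,8aS)-1-[(3E,7E)-1-(benzenesulfonyl)-4,8,12-trimethyltrideca-3,7,11-trien-1-yl]-2,5,5,8a-tetramethyldecahydronaphthalen-2-ol (both C11 epimers) | CC(C)=CCC/C(C)=C/CC/C(C)=C/CC([C@@H]1[C@@]2(C)CCCC(C)(C)[C@H]2CC[C@@]1(C)O)S(=O)(=O)c1ccccc1 | intermediate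
26 | (1R,2R,4aR,8aS)-2,5,5,8a-tetramethyl-1-[(3E,7E)-4,8,12-trimethyltrideca-3,7,11-trien-1-yl]decahydronaphthalen-2-ol | CC(C)=CCC/C(C)=C/CC/C(C)=C/CC[C@@H]1[C@@]2(C)CCCC(C)(C)[C@H]2CC[C@@]1(C)O | target

## Step count and least certain steps

Total: 16 steps. Longest linear sequence: 15 steps (1 → 26 through steps 1, 2 and 4–16); step 3 is a one-step side branch.

**Step 4 (key step).** The most likely failure is a slow and unselective addition. C5 is shielded by the C4 gem-dimethyl group and by the α-substituent, so uncatalysed 1,2-addition, deprotonation of the doubly activated CH2 and a racemic background reaction can overtake the catalysed pathway, and the crowded magnesium enolate may then methylate incompletely. The fallback sets out from 5 and returns at 10. The Grignard reagent 7 would be transmetalated with ZnCl2 (0.5 equiv) to bis[2-(2-methyl-1,3-dioxolan-2-yl)ethyl]zinc F1, a nucleophile with no uncatalysed background addition. Its conjugate addition to 5 under Cu(OTf)2 and a chiral phosphoramidite, with the zinc enolate trapped by Me3SiOTf, would give the silyl enol ether tert-butyl 2-[(6R)-5,5-dimethyl-6-[2-(2-methyl-1,3-dioxolan-2-yl)ethyl]-2-(trimethylsilyloxy)cyclohex-1-en-1-yl]acetate F2, which can be purified before the quaternary centre is made. Benzyltrimethylammonium fluoride in the presence of 8 would then release the regiodefined enolate and methylate it at C10, again anti to the C5 chain, to give 10.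

**Step 9.** The most likely failures are poor facial selectivity at C9 (a synclinal approach competing with the antiperiplanar one) and collapse of the oxocarbenium ion by proton loss before the crowded C8–C9 bond forms.

**Step 2.** The most likely failure is Reformatsky addition of 4 to the ketone of 2 or of 5 outrunning transmetalation, together with base-induced migration of the double bond of 5. The fallback sets out from 2 and returns at 5. Stille coupling of 2 with allyltributylstannane (Pd(PPh3)4, CuI) would give 4,4-dimethyl-2-(prop-2-en-1-yl)cyclohex-2-en-1-one F3. The electron-rich terminal alkene would be cleaved selectively with OsO4 (cat.)/NaIO4 to 2-(3,3-dimethyl-6-oxocyclohex-1-en-1-yl)acetaldehyde F4, and NaClO2/NaH2PO4 would oxidise this to 2-(3,3-dimethyl-6-oxocyclohex-1-en-1-yl)acetic acid F5. tert-Butyl 2,2,2-trichloroacetimidate with catalytic BF3·OEt2 would esterify F5 to 5. The carbon–carbon bond is then made with a neutral allyl donor that cannot add to the ketone.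

**Step 15.** The most likely failure is incomplete C-alkylation. The carbanion at C11 is shielded by C8 and C10, so proton transfer from the allylic bromide, its elimination, or O-alkylation of the alkoxide may intervene. The fallback sets out from 22 and returns at 25. Et3SiOTf/2,6-lutidine would silylate the tertiary hydroxyl to triethyl{[(1R,2R,4aR,8aS)-1-[(benzenesulfonyl)methyl]-2,5,5,8a-tetramethyldecahydronaphthalen-2-yl]oxy}silane F6. Its monolithiated sulfone (n-BuLi, 1.05 equiv), free of a basic alkoxide, would be alkylated with 23 to {[(1R,2R,4aR,8aS)-1-[(3E,7E)-1-(benzenesulfonyl)-4,8,12-trimethyltrideca-3,7,11-trien-1-yl]-2,5,5,8a-tetramethyldecahydronaphthalen-2-yl]oxy}triethylsilane F7. Bu4NF would remove the silyl group to give 25.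

## Further compounds

F1 | step 4 | bis[2-(2-methyl-1,3-dioxolan-2-yl)ethyl]zinc | CC1(CC[Zn]CCC2(C)OCCO2)OCCO1
F2 | step 4 | tert-butyl 2-[(6R)-5,5-dimethyl-6-[2-(2-methyl-1,3-dioxolan-2-yl)ethyl]-2-(trimethylsilyloxy)cyclohex-1-en-1-yl]acetate | CC(C)(C)OC(=O)CC1=C(O[Si](C)(C)C)CCC(C)(C)[C@H]1CCC2(C)OCCO2
F3 | step 2 | 4,4-dimethyl-2-(prop-2-en-1-yl)cyclohex-2-en-1-one | C=CCC1=CC(C)(C)CCC1=O
F4 | step 2 | 2-(3,3-dimethyl-6-oxocyclohex-1-en-1-yl)acetaldehyde | O=CCC1=CC(C)(C)CCC1=O
F5 | step 2 | 2-(3,3-dimethyl-6-oxocyclohex-1-en-1-yl)acetic acid | OC(=O)CC1=CC(C)(C)CCC1=O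
F6 | step 15 | triethyl{[(1R,2R,4aR,8aS)-1-[(benzenesulfonyl)methyl]-2,5,5,8a-tetramethyldecahydronaphthalen-2-yl]oxy}silane | O=S(=O)(C[C@@H]1[C@@]2(C)CCCC(C)(C)[C@H]2CC[C@@]1(C)O[Si](CC)(CC)CC)c1ccccc1
F7 | step 15 | {[(1R,2R,4aR,8aS)-1-[(3E,7E)-1-(benzenesulfonyl)-4,8,12-trimethyltrideca-3,7,11-trien-1-yl]-2,5,5,8a-tetramethyldecahydronaphthalen-2-yl]oxy}triethylsilane (both C11 epimers) | CC(C)=CCC/C(C)=C/CC/C(C)=C/CC([C@@H]1[C@@]2(C)CCCC(C)(C)[C@H]2CC[C@@]1(C)O[Si](CC)(CC)CC)S(=O)(=O)c1ccccc1
A1 | alternative 1 | methyl (6Z)-7,11-dimethyl-3-oxododeca-6,10-dienoate | COC(=O)CC(=O)CC/C=C(/C)CCC=C(C)C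
A2 | alternative 1 | methyl (1R,4aR,8aS)-5,5,8a-trimethyl-2-oxodecahydronaphthalene-1-carboxylate | COC(=O)[C@@H]1[C@@]2(C)CCCC(C)(C)[C@H]2CCC1=O
A3 | alternative 2 | (1R,2S,4S)-2-ethenyl-1,3,3,5-tetramethylbicyclo[2.2.2]oct-5-en-2-ol | C=C[C@]1(O)C(C)(C)[C@H]2CC[C@]1(C)C=C2C
A4 | alternative 2 | (4aR,8aS)-1,1,4a,6-tetramethyl-3,4,4a,7,8,8a-hexahydronaphthalen-2(1H)-one | CC1=C[C@@]2(C)CCC(=O)C(C)(C)[C@H]2CC1
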